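**Retrosynthetic overview** (numbering: ring A = C1–C5/C10, ring B = C5–C10, C11 = methylene on C4, C12/C13/C14 = methyls on C5/C8/C9, C15 = benzylic CH2, C1'–C6' = quinone)
1. The quinone is unmasked last from a 5'-methoxy-2',3',6'-tris(methoxymethoxy)aryl group (deprotection, autoxidation); C13 comes from a C8 ketone by one-carbon homologation and axial protonation.
2. Key disconnection at quaternary C9 (bonds C9–C10 and C9–C15): ring B is grown from the cyclopentanone ring C5–C6–C7–C8–C10 of a cis-hydrindanone by inserting C9 (with C14, from 1,1-dibromoethane) between C8 and C10; the ring-expanded C8=C9 enolate is benzylated in the same flask by the arylmethyl bromide.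
3. Enabling feature: C9 is a quaternary carbon lying between C8, which can carry a carbonyl (later CH–CH3), and the ring-fusion methine C10; a C8 ketone in a five-membered ring therefore supplies both the migration origin and, after the shift, the enolate that accepts C15.
4. The cis-hydrindanone comes from 3-methylcyclopent-2-enone by asymmetric conjugate addition of a 5-chloropent-1-en-2-yl metal (sets C5) and intramolecular enolate alkylation (closes ring A with C4=C11 already in place).
5. Ring order: cyclopentanone (bought) → ring A → ring B by one-carbon ring expansion → quinone (carried as protected arene, oxidised last).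

Key step: step 10

**Remarks**
- Faces: the α-face of ring B is the face carrying C10–H and C12; the β-face carries C14 and C13 in the target.
- Assumption: 5-chloropent-1-yne, 3-methylcyclopent-2-en-1-one, 2-methoxy-1,4-benzoquinone and B-bromo-9-borabicyclo[3.3.1]nonane are taken as commercial; the ligand antipode in step 2 is the one that gives the (R)-adduct, to be fixed by a test reaction.
- The configuration at the carbinol carbon of 9 is of no consequence, since that carbon becomes the C8 carbonyl in step 10.

**Step 1**
Reactants: 1 5-chloropent-1-yne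
Product: 3 2-bromo-5-chloropent-1-ene, via alkenylborane 2 (not isolated)
Conditions: B-Br-9-BBN, CH2Cl2, 0 °C; then AcOH, 0 °C → rt
Reagents that add atoms: B-bromo-9-borabicyclo[3.3.1]nonane, BrB1C2CCCC1CCC2
Why: Syn-bromoboration of the terminal alkyne places bromine on the internal carbon and protonolysis of the C–B bond by acetic acid leaves the 2-bromo-1-alkene (haloboration–protodeboronation), the alkyl chloride being inert.

**Step 2**
Reactants: 3 2-bromo-5-chloropent-1-ene; 4 3-methylcyclopent-2-en-1-one
Product: 7 (3R)-3-(5-chloropent-1-en-2-yl)-3-methylcyclopentan-1-one, via vinyllithium 5 (not isolated), via alkenylalane 6 (not isolated)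
Conditions: t-BuLi (2 equiv), Et2O, −78 °C; Me2AlCl, −78 → −30 °C; then 4, CuTC (copper thiophene-2-carboxylate, monovalent copper, 10 mol %), chiral N,N-bis(1-arylethyl)-P,P-diphenylphosphinous amide (11 mol %), Et2O, −30 °C; H2O
Reagents that add atoms: none
Why: Copper-catalysed asymmetric conjugate addition of an alkenylalane to a β-substituted cyclic enone creates the quaternary carbon C5, the chiral aminophosphine–copper complex selecting the enone face that leads to the (R)-adduct and the alkenyl group transferring in preference to methyl.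

**Step 3**
Reactants: 7 (3R)-3-(5-chloropent-1-en-2-yl)-3-methylcyclopentan-1-one
Product: 8 (3aR,7aR)-3a-methyl-4-methylideneoctahydro-1H-inden-1-one (cis-fused)
Conditions: t-BuOK, t-BuOH/THF, rt
Reagents that add atoms: none
Why: Intramolecular enolate C-alkylation (the ring-closing half of a methylenecyclohexane annulation) closes ring A by 6-exo-tet displacement of chloride at C1 by the C10 enolate carbon, and because the tether hangs from C5 the new C10–C1 bond can only form cis to it, so C10–H ends up cis to C12.

**Step 4**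
Reactants: 8 (3aR,7aR)-3a-methyl-4-methylideneoctahydro-1H-inden-1-one
Product: 9 (1S,3aR,7aR)-1-(1,1-dibromoethyl)-3a-methyl-4-methylideneoctahydro-1H-inden-1-ol
Conditions: CH3CHBr2, LDA, THF/Et2O, −95 °C; then 8, −95 → −78 °C; H2O
Reagents that add atoms: 1,1-dibromoethane, CC(Br)Br
Why: 1,2-Addition of the carbenoid 1,1-dibromoethyllithium to the cyclopentanone (first stage of a dibromoalkyllithium homologation of cycloalkanones) is fast at low temperature and should occur from the convex α-face, syn to C10–H.

**Step 5**
Reactants: 10 2-methoxy-1,4-benzoquinone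
Product: 11 5-methoxybenzene-1,2,4-triyl triacetate
Conditions: Ac2O, H2SO4 (cat.), rt
Reagents that add atoms: acetic anhydride, CC(=O)OC(C)=O
Why: Thiele–Winter acetoxylation: acid-catalysed conjugate addition of acetate to the enone half that is not deactivated by the methoxy group (at C5 of the quinone), then enolisation and acetylation, gives the 1,2,4-triacetoxy-5-methoxy pattern.

**Step 6**
Reactants: 11 5-methoxybenzene-1,2,4-triyl triacetate
Product: 12 5-methoxybenzene-1,2,4-triol
Conditions: HCl (cat.), MeOH (degassed), Ar, rt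
Reagents that add atoms: none
Why: Acid-catalysed transesterification with methanol removes the three aryl acetates, and the acidic, oxygen-free medium keeps the air-sensitive triol from oxidising.

**Step 7**
Reactants: 12 5-methoxybenzene-1,2,4-triol
Product: 13 1-methoxy-2,4,5-tris(methoxymethoxy)benzene
Conditions: MOMCl, i-Pr2NEt, CH2Cl2, 0 °C → rt, Ar
Reagents that add atoms: chloromethyl methyl ether, COCCl
Why: O-Alkylation of the three phenols with chloromethyl methyl ether gives base-stable MOM ethers that direct the metalation in step 8 and are removed together in step 14.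

**Step 8**
Reactants: 13 1-methoxy-2,4,5-tris(methoxymethoxy)benzene
Product: 15 [3-methoxy-2,5,6-tris(methoxymethoxy)phenyl]methanol, via aryllithium 14 (not isolated)
Conditions: n-BuLi, TMEDA, THF, 0 °C; (CH2O)n, −78 °C → rt; H2O
Reagents that add atoms: formaldehyde (as paraformaldehyde), C=O
Why: Directed ortho-metalation removes the hydrogen flanked by two OMOM groups in preference to the one between OMOM and OMe, and the aryllithium is hydroxymethylated by formaldehyde.

**Step 9**
Reactants: 15 [3-methoxy-2,5,6-tris(methoxymethoxy)phenyl]methanol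
Product: 16 3-(bromomethyl)-1-methoxy-2,4,5-tris(methoxymethoxy)benzene
Conditions: CBr4, PPh3, CH2Cl2, 0 °C
Reagents that add atoms: tetrabromomethane, BrC(Br)(Br)Br
Why: Appel bromination converts the benzylic alcohol into the bromide under neutral conditions that spare the MOM ethers.

**Step 10**
Reactants: 9 (1S,3aR,7aR)-1-(1,1-dibromoethyl)-3a-methyl-4-methylideneoctahydro-1H-inden-1-ol; 16 3-(bromomethyl)-1-methoxy-2,4,5-tris(methoxymethoxy)benzene
Product: 19 (1S,4aR,8aR)-1-{[3-methoxy-2,5,6-tris(methoxymethoxy)phenyl]methyl}-1,4a-dimethyl-5-methylideneoctahydronaphthalen-2(1H)-one, via β-oxido carbenoid 17 (not isolated), via lithium enolate 18 (not isolated)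
Conditions: n-BuLi (2.1 equiv), THF, −95 → −20 °C; then DMPU, 16, −78 → 0 °C
Reagents that add atoms: none
Why: Deprotonation of the hydroxyl and bromine–lithium exchange give the β-oxido carbenoid 17, in which the alkoxide pushes the more substituted ring bond C8–C10 onto the carbenoid carbon C9 with loss of bromide, so that C9 with C14 is inserted between C8 and C10 and the five-membered ring becomes six-membered ring B as the regiodefined lithium enolate 18 (C8=C9), which is then C-benzylated by 16. The closest known reaction type is the β-oxido carbenoid ring enlargement of cycloalkanones with 1,1-dibromoalkanes, followed by alkylation of a tetrasubstituted lithium enolate with a benzylic bromide as in reductive alkylations of octalones. Ring B is not closed by a cyclisation but arises by a 1,2-alkyl shift (one-carbon ring expansion of the cyclopentane C5–C6–C7–C8–C10), and no other ring is formed. C10 migrates with retention, so the cis C5/C10 fusion from step 3 is carried over, and C9 is set in the alkylation, where the bromide should approach the enolate from the convex α-face (syn to C10–H) through the half-chair that has C10–H axial and C12 equatorial, because the β-face of that conformer is screened by axial C4 of ring A and the alternative half-chair blocks both faces (axial C12 on the α-face, axial C1 on the β-face). The step needs migration of C10 and not C7 (secured by the higher migratory aptitude of the secondary ring-fusion carbon), C- over O-alkylation (lithium enolate, benzylic bromide, DMPU) and mono-alkylation (C9 has no hydrogen left and proton transfer to C7 is slow at low temperature).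

**Step 11**
Reactants: 19 (1S,4aR,8aR)-1-{[3-methoxy-2,5,6-tris(methoxymethoxy)phenyl]methyl}-1,4a-dimethyl-5-methylideneoctahydronaphthalen-2(1H)-one
Product: 20 (1S,4aR,8aR)-2-(methoxymethylidene)-1-{[3-methoxy-2,5,6-tris(methoxymethoxy)phenyl]methyl}-1,4a-dimethyl-5-methylidenedecahydronaphthalene (E/Z mixture)
Conditions: Ph3P(CH2OMe)Cl, t-BuOK, THF, 0 °C → reflux
Reagents that add atoms: (methoxymethyl)triphenylphosphonium chloride, COC[P+](c1ccccc1)(c1ccccc1)c1ccccc1.[Cl-]
Why: Wittig olefination with the small methoxymethylidene ylide homologates the hindered C8 ketone to the enol ether that carries C13, both alkene isomers converging in step 12.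

**Step 12**
Reactants: 20 (1S,4aR,8aR)-2-(methoxymethylidene)-1-{[3-methoxy-2,5,6-tris(methoxymethoxy)phenyl]methyl}-1,4a-dimethyl-5-methylidenedecahydronaphthalene
Product: 22 [(1S,2S,4aR,8aS)-1-{[3-methoxy-2,5,6-tris(methoxymethoxy)phenyl]methyl}-1,4a-dimethyl-5-methylidenedecahydronaphthalen-2-yl]methanol, via aldehyde 21 (not isolated)
Conditions: aq HCl (cat.), THF, 0 °C → rt; then NaBH4, EtOH, 0 °C
Reagents that add atoms: water, O
Why: Enol ether hydrolysis protonates C8 axially from the α-face, anti to the axial C14 methyl of the preferred chair (C14 axial, arylmethyl equatorial), so the formyl carbon becomes equatorial and cis to C14 (8S), and immediate borohydride reduction fixes this centre before it can epimerise.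

**Step 13**
Reactants: 22 [(1S,2S,4aR,8aS)-1-{[3-methoxy-2,5,6-tris(methoxymethoxy)phenyl]methyl}-1,4a-dimethyl-5-methylidenedecahydronaphthalen-2-yl]methanol
Product: 24 1-methoxy-2,4,5-tris(methoxymethoxy)-3-{[(1R,2S,4aR,8aS)-1,2,4a-trimethyl-5-methylidenedecahydronaphthalen-1-yl]methyl}benzene, via mesylate 23 (not isolated)
Conditions: MsCl, Et3N, CH2Cl2, 0 °C; then LiEt3BH, THF, reflux
Reagents that add atoms: none
Why: Mesylation followed by SN2 hydride displacement with LiEt3BH deoxygenates the primary alcohol to the C13 methyl without touching the C8 stereocentre, the alkene or the MOM ethers.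

**Step 14**
Reactants: 24 1-methoxy-2,4,5-tris(methoxymethoxy)-3-{[(1R,2S,4aR,8aS)-1,2,4a-trimethyl-5-methylidenedecahydronaphthalen-1-yl]methyl}benzene
Product: 27 2-hydroxy-5-methoxy-3-{[(1R,2S,4aR,8aS)-1,2,4a-trimethyl-5-methylidenedecahydronaphthalen-1-yl]methyl}cyclohexa-2,5-diene-1,4-dione (CID21727418), via tris(trimethylsilyl) ether 25 (not isolated), via triol 26 (not isolated)
Conditions: TMSOTf, 2,2'-bipyridyl, CH2Cl2, 0 °C; H2O; then air, pH 7 buffer/EtOAc, rt
Reagents that add atoms: none
Why: TMSOTf with 2,2'-bipyridyl cleaves aryl MOM ethers under non-acidic conditions via the aryl silyl ethers, which water hydrolyses, so the exocyclic alkene should survive, and the 1,2,4-triol autoxidises to the only quinone it can form, the 2-hydroxy-5-methoxy-1,4-benzoquinone.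

**Compound list**
1 | 5-chloropent-1-yne | C#CCCCCl | starting material
2 | 9-[(Z)-2-bromo-5-chloropent-1-en-1-yl]-9-borabicyclo[3.3.1]nonane | ClCCC/C(Br)=C/B1C2CCCC1CCC2 | intermediate
3 | 2-bromo-5-chloropent-1-ene | C=C(Br)CCCCl | intermediate
4 | 3-methylcyclopent-2-en-1-one | CC1=CC(=O)CC1 | starting material
5 | (5-chloropent-1-en-2-yl)lithium | [Li]C(=C)CCCCl | intermediate
6 | (5-chloropent-1-en-2-yl)dimethylalane | C[Al](C)C(=C)CCCCl | intermediate
7 | (3R)-3-(5-chloropent-1-en-2-yl)-3-methylcyclopentan-1-one | ClCCCC(=C)[C@]1(C)CCC(=O)C1 | intermediate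
8 | (3aR,7aR)-3a-methyl-4-methylideneoctahydro-1H-inden-1-one | C=C1CCC[C@H]2C(=O)CC[C@@]12C | intermediate
9 | (1S,3aR,7aR)-1-(1,1-dibromoethyl)-3a-methyl-4-methylideneoctahydro-1H-inden-1-ol | C=C1CCC[C@H]2[C@](O)(C(C)(Br)Br)CC[C@@]12C | intermediate
10 | 2-methoxy-1,4-benzoquinone | COC1=CC(=O)C=CC1=O | starting material
11 | 5-methoxybenzene-1,2,4-triyl triacetate | COc1cc(OC(C)=O)c(OC(C)=O)cc1OC(C)=O | intermediate
12 | 5-methoxybenzene-1,2,4-triol | COc1cc(O)c(O)cc1O | intermediate
13 | 1-methoxy-2,4,5-tris(methoxymethoxy)benzene | COc1cc(OCOC)c(OCOC)cc1OCOC | intermediate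
14 | [3-methoxy-2,5,6-tris(methoxymethoxy)phenyl]lithium | [Li]c1c(OCOC)c(OCOC)cc(OC)c1OCOC | intermediate
15 | [3-methoxy-2,5,6-tris(methoxymethoxy)phenyl]methanol | OCc1c(OCOC)c(OCOC)cc(OC)c1OCOC | intermediate
16 | 3-(bromomethyl)-1-methoxy-2,4,5-tris(methoxymethoxy)benzene | BrCc1c(OCOC)c(OCOC)cc(OC)c1OCOC | intermediate
17 | dilithiated β-oxido carbenoid of 9 (lithium alkoxide, 1-bromo-1-lithioethyl group; carbenoid carbon configurationally labile) | C=C1CCC[C@H]2[C@](O[Li])(C(C)(Br)[Li])CC[C@@]12C | intermediate
18 | lithium (4aR,8aR)-1,4a-dimethyl-5-methylidene-3,4,4a,5,6,7,8,8a-octahydronaphthalen-2-olate | C=C1CCC[C@H]2C(C)=C(O[Li])CC[C@@]12C | intermediate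
19 | (1S,4aR,8aR)-1-{[3-methoxy-2,5,6-tris(methoxymethoxy)phenyl]methyl}-1,4a-dimethyl-5-methylideneoctahydronaphthalen-2(1H)-one | C=C1CCC[C@H]2[C@](C)(Cc3c(OCOC)c(OCOC)cc(OC)c3OCOC)C(=O)CC[C@@]12C | intermediate
20 | (1S,4aR,8aR)-2-(methoxymethylidene)-1-{[3-methoxy-2,5,6-tris(methoxymethoxy)phenyl]methyl}-1,4a-dimethyl-5-methylidenedecahydronaphthalene (E/Z mixture) | C=C1CCC[C@H]2[C@](C)(Cc3c(OCOC)c(OCOC)cc(OC)c3OCOC)C(=COC)CC[C@@]12C | intermediate
21 | (1S,2S,4aR,8aS)-1-{[3-methoxy-2,5,6-tris(methoxymethoxy)phenyl]methyl}-1,4a-dimethyl-5-methylidenedecahydronaphthalene-2-carbaldehyde | C=C1CCC[C@H]2[C@](C)(Cc3c(OCOC)c(OCOC)cc(OC)c3OCOC)[C@@H](C=O)CC[C@@]12C | intermediate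
22 | [(1S,2S,4aR,8aS)-1-{[3-methoxy-2,5,6-tris(methoxymethoxy)phenyl]methyl}-1,4a-dimethyl-5-methylidenedecahydronaphthalen-2-yl]methanol | C=C1CCC[C@H]2[C@](C)(Cc3c(OCOC)c(OCOC)cc(OC)c3OCOC)[C@@H](CO)CC[C@@]12C | intermediate
23 | methanesulfonate of 22 | C=C1CCC[C@H]2[C@](C)(Cc3c(OCOC)c(OCOC)cc(OC)c3OCOC)[C@@H](COS(C)(=O)=O)CC[C@@]12C | intermediate
24 | 1-methoxy-2,4,5-tris(methoxymethoxy)-3-{[(1R,2S,4aR,8aS)-1,2,4a-trimethyl-5-methylidenedecahydronaphthalen-1-yl]methyl}benzene | C=C1CCC[C@H]2[C@](C)(Cc3c(OCOC)c(OCOC)cc(OC)c3OCOC)[C@@H](C)CC[C@@]12C | intermediate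
25 | tris(trimethylsilyl) ether of 26 | C=C1CCC[C@H]2[C@](C)(Cc3c(O[Si](C)(C)C)c(O[Si](C)(C)C)cc(OC)c3O[Si](C)(C)C)[C@@H](C)CC[C@@]12C | intermediate
26 | 5-methoxy-3-{[(1R,2S,4aR,8aS)-1,2,4a-trimethyl-5-methylidenedecahydronaphthalen-1-yl]methyl}benzene-1,2,4-triol | C=C1CCC[C@H]2[C@](C)(Cc3c(O)c(O)cc(OC)c3O)[C@@H](C)CC[C@@]12C | intermediate
27 | 2-hydroxy-5-methoxy-3-{[(1R,2S,4aR,8aS)-1,2,4a-trimethyl-5-methylidenedecahydronaphthalen-1-yl]methyl}cyclohexa-2,5-diene-1,4-dione | C=C1CCC[C@H]2[C@](C)(CC3=C(O)C(=O)C=C(OC)C3=O)[C@@H](C)CC[C@@]12C | target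

**Step count and risks**
Total step count: 14. Longest linear sequence: 10 steps (steps 5–9, then 10–14).

Steps most likely to fail:

1. Step 10. The benzylation of enolate 18 may show poor or reversed facial selectivity at C9, and migration of C7 may compete with migration of C10 in the 1,2-shift. The fallback reverses the order in which the two C9 substituents are installed and sets out from 8. Addition of dibromomethyllithium (CH2Br2, LDA, −95 °C) should give the dibromomethyl carbinol F1. Treatment with n-BuLi (2 equiv) and trapping of the ring-expanded enolate with 16 should give the 1-arylmethyl ketone F2 as a C1-epimer mixture. Methylation of its more substituted enolate (t-BuOK, t-BuOH, MeI) then brings the methyl group in last, from the face that the benzylic bromide would otherwise have taken, and returns to the route at 19.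

2. Step 2. The conjugate addition may give insufficient enantioselectivity or competing methyl transfer from aluminium. The fallback exchanges the roles of the two carbon groups and sets out from 3. The vinyllithium 5 is added to 3-ethoxycyclopent-2-en-1-one to give the tertiary allylic alcohol F3, which on acidic work-up (Stork–Danheiser transposition) should give the dienone F4. A copper-catalysed asymmetric 1,4-addition of MeMgBr (Cu(OTf)2, chiral N-heterocyclic carbene ligand, Et2O, −30 °C) then forms the quaternary centre and returns to the route at 7.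

3. Step 11. Enolisation towards C7 and steric shielding of the C8 carbonyl by the adjacent quaternary C9 may stop the olefination. The fallback sets out from 19 and introduces C13 by carbonylation. KHMDS and PhNTf2 should give the enol triflate F5. Methoxycarbonylation (Pd(OAc)2, PPh3, CO, MeOH, Et3N, DMF) should give the unsaturated methyl ester F6. Conjugate reduction with Mg in MeOH, with protonation and equilibration to the equatorial ester, should give the saturated ester F7, and LiAlH4 reduction returns to the route at 22.

**Further compounds**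
F1 | step 10 | (1S,3aR,7aR)-1-(dibromomethyl)-3a-methyl-4-methylideneoctahydro-1H-inden-1-ol | C=C1CCC[C@H]2[C@](O)(C(Br)Br)CC[C@@]12C
F2 | step 10 | (4aR,8aS)-1-{[3-methoxy-2,5,6-tris(methoxymethoxy)phenyl]methyl}-4a-methyl-5-methylideneoctahydronaphthalen-2(1H)-one (C1 epimers) | C=C1CCC[C@H]2C(Cc3c(OCOC)c(OCOC)cc(OC)c3OCOC)C(=O)CC[C@@]12C
F3 | step 2 | 1-(5-chloropent-1-en-2-yl)-3-ethoxycyclopent-2-en-1-ol | CCOC1=CC(O)(CC1)C(=C)CCCCl
F4 | step 2 | 3-(5-chloropent-1-en-2-yl)cyclopent-2-en-1-one | C=C(CCCCl)C1=CC(=O)CC1
F5 | step 11 | (1S,4aR,8aR)-1-{[3-methoxy-2,5,6-tris(methoxymethoxy)phenyl]methyl}-1,4a-dimethyl-5-methylidene-1,4,4a,5,6,7,8,8a-octahydronaphthalen-2-yl trifluoromethanesulfonate | C=C1CCC[C@H]2[C@](C)(Cc3c(OCOC)c(OCOC)cc(OC)c3OCOC)C(OS(=O)(=O)C(F)(F)F)=CC[C@@]12C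
F6 | step 11 | methyl (1S,4aR,8aR)-1-{[3-methoxy-2,5,6-tris(methoxymethoxy)phenyl]methyl}-1,4a-dimethyl-5-methylidene-1,4,4a,5,6,7,8,8a-octahydronaphthalene-2-carboxylate | C=C1CCC[C@H]2[C@](C)(Cc3c(OCOC)c(OCOC)cc(OC)c3OCOC)C(C(=O)OC)=CC[C@@]12C
F7 | step 11 | methyl (1S,2S,4aR,8aS)-1-{[3-methoxy-2,5,6-tris(methoxymethoxy)phenyl]methyl}-1,4a-dimethyl-5-methylidenedecahydronaphthalene-2-carboxylate | C=C1CCC[C@H]2[C@](C)(Cc3c(OCOC)c(OCOC)cc(OC)c3OCOC)[C@@H](C(=O)OC)CC[C@@]12C
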